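A small charge of L sets this problem: oak received 0.475 M of L against 0.50 M of Z, fed over 20 min, and the flask asked about is oak itself, carried on to 3.0 d.

| setting | oak | larch | flask |
|---|---|---|---|
| Z | 0.50 M | 0.50 M | 0.50 M |
| L | 0.475 M (fed, over 20 min) | 0.71 M (fed, over 20 min) | 0.475 M (fed, over 20 min) |
| remark | the very flask that is asked about, followed so far | run made earlier |  |
| time |  |  | 3.0 d |

oak run (percent of the Z charged)

| time / h | Z / % | Q / % |
|---|---|---|
| 0.833 | 79.7 | 17.3 |
| 2.00 | 58.3 | 35.8 |
| 4.00 | 36.6 | 53.3 |
| 6.00 | 25.8 | 61.0 |
| 8.00 | 19.2 | 65.9 |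
| 12.0 | 11.6 | 69.1 |
| 15.0 | 9.5 | 71.2 |

larch run (percent of the Z charged)

| time / d | Z / % | Q / % |
|---|---|---|
| 0.167 | 28.3 | 64.2 |
| 0.500 | 3.9 | 84.9 |
| 0.833 | 0.8 | 88.2 |
| 1.25 | 0.1 | 88.1 |
| 1.67 | 0.3 | 88.4 |
| 2.50 | 0.1 | 87.8 |
| 3.00 | 0 | 88.6 |

(scatter of a reading: 0.3 percentage points)

- why nothing more happens at 3.0 d, or that something still does (it is still moving / all of Z has reacted / L has run out first / forward and back rates have come level)
- part of the Z gone at 3.0 d
- the Q standing at 3.0 d, as a percentage of the Z charged
- the G standing at 3.0 d, as a percentage of the Z charged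

- the numbers in the tables scatter with a standard deviation of 0.3 percentage points
- the reaction counts as stopped when no species that holds the Z changes by six tenths of a point or more over the second half of the time

In oak, Z starts with an apparent first-order constant of 0.272 h⁻¹, and larch, with its larger charge of L, shows 0.248 h⁻¹ between its first two readings, so the two slopes lie close although [L] differs. Q crosses Z in oak near 3.15 h. A knee follows, for between 12.0 h and 15.0 h the oak constant has dropped to 0.0666 h⁻¹, lower than at the start. A step of Z without L has a constant that does not fall, so my own reckoning lets each Z that becomes Q or G take one L. That gives oak a level to run into: 95.0 % is the L ceiling, the charge of L over the charge of Z, the most of the Z that can become Q and G, which makes L the limiting reagent, and this reckoning, which counts Q and G as the products, draws the level of Z at 5.00 %. Larch has a ceiling of 142 %, above the whole of its Z, and its Z reads 0 % at the end.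

At 15.0 h oak stands 4.5 percentage points above that reckoned level, and that excess last halved in about 5.43 h, far shorter than 3.0 d. I therefore expect that L runs out first, with 95.0 % of Z gone. The late share of Z lost that appears as Q, 54.6 %, puts Q near 73.7 % and G near 21.3 %.

The forecast differs, reasoning that “the G path needs no L, Z keeps falling even as L dwindles”: all of Z has reacted, with 99.8 % gone, Q 76.7 % and G 23.1 %.

The flask gives L has run out first, with 95.8 % of Z gone, Q 72.5 % and G 22.5 %.

    Z ⇌ X (K = 0.00390, k = 0.540 h⁻¹)
    X ⇌ J (K = 1.90, k = 21.0 h⁻¹)
    L + X → Q (k = 390 L mol⁻¹ h⁻¹)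
    L + J → G (k = 620 L mol⁻¹ h⁻¹)
    X → E (k = 0.340 h⁻¹)

In oak, Q and G together stand at 95.0 % against the L ceiling of 95.0 %, with L at 0 % of its charge and its half-life through L + J at that time, 0.30 d, shorter than 3.0 d, while the 0.80 points of Z gone beyond the ceiling stands beside 0.735 % passed from X into E. The neighbouring flask with 0.12 M of L has a ceiling of 24.0 %, holds Q and G together at 24.0 %, and keeps 68.4 % of its Z.

The earlier runs and the new flask stem from a simulated flask with made-up constants; noise was put on by code.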